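**Retrosynthetic overview**
1. Target 9 ⇐ hydroxyl-directed reduction of the C6 ketone of enone diol 8 ⇐ acetal hydrolysis of acetonide 7.
2. 7 ⇐ β,γ-unsaturated ketone 4 by anti-epoxidation, epoxide → γ-hydroxy-enone isomerisation (sets C3, creates C1=C2) and benzoylation.
3. 4 ⇐ one-carbon ring expansion (1,2-alkenyl shift) of 1-vinylcyclopent-2-enol 3 with simultaneous C7–OBz bond formation.
4. 3 ⇐ enantiopure cyclopentenone acetonide 1 (carries C4 and C5) + vinylmagnesium bromide 2 (brings C1 and C7).
5. Ring order: the cyclopentene with its dioxolane is bought, expanded to the cyclohexene in step 2, and the dioxolane is removed in step 4.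

Assumption: the (3aS,6aS) antipode of cyclopentenone acetonide 1 is bought (both antipodes are catalogue items). Locants C1–C7 in the text are those of the target: C1 carries C7H2O, C2 is the vinylic CH, C3 is CH–OBz, C4–C6 are the carbinol carbons.

**Step 1**
Reactants: 1 (3aS,6aS)-2,2-dimethyl-3a,6a-dihydro-4H-cyclopenta[d][1,3]dioxol-4-one; 2 vinylmagnesium bromide
Product: 3 (3aS,4R,6aS)-4-ethenyl-2,2-dimethyl-3a,6a-dihydro-4H-cyclopenta[d][1,3]dioxol-4-ol
Conditions: THF, −78 °C; then H2O
Reagents that add atoms: none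
Why: 1,2-Grignard addition to the enone carbonyl from the convex face opposite the cis-fused dioxolane (established selectivity for this enone) gives the tertiary bis-allylic alcohol with vinyl trans to the acetal oxygens; this carbinol centre is erased in step 2.

**Step 2**
Reactants: 3 (3aS,4R,6aS)-4-ethenyl-2,2-dimethyl-3a,6a-dihydro-4H-cyclopenta[d][1,3]dioxol-4-ol
Product: 4 [(3aS,7aS)-2,2-dimethyl-4-oxo-3a,4,5,7a-tetrahydro-1,3-benzodioxol-5-yl]methyl benzoate (epimers at the CH bearing CH2OBz)
Conditions: (BzO)2 (1.5 equiv), fac-Ir(ppy)3 (1 mol %), degassed MeCN, blue LEDs, 25 °C; crude product filtered through neutral alumina and used at once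
Reagents that add atoms: dibenzoyl peroxide, O=C(OOC(=O)c1ccccc1)c1ccccc1
Why: Proposed new method: a benzoyloxy radical (from single-electron reduction of the peroxide by the excited Ir catalyst) adds to the unhindered terminal CH2 of the vinyl group; the resulting secondary radical at C1 closes 3-exo onto C2 of the ring alkene and β-scission of the old C6–C2 ring bond gives the ring-enlarged α-hydroxy radical at C6 (a net 1,2-alkenyl shift, cyclopentene → cyclohexene), which is oxidised by Ir(IV) (or by the peroxide in a chain) to the ketone with loss of benzoic acid; the closest known reaction types are the radical addition/1,2-aryl-migration ("radical semipinacol") of α-aryl allylic alcohols and the Dowd–Beckwith ring expansion, neither shown for an unstrained 1-vinylcyclopent-2-enol with an acyloxy radical; the new C1 centre is later made sp2, so its configuration does not matter.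

**Step 3**
Reactants: 4 [(3aS,7aS)-2,2-dimethyl-4-oxo-3a,4,5,7a-tetrahydro-1,3-benzodioxol-5-yl]methyl benzoate
Product: 7 [(3aS,7R,7aS)-7-(benzoyloxy)-2,2-dimethyl-4-oxo-3a,4,7,7a-tetrahydro-1,3-benzodioxol-5-yl]methyl benzoate, via anti-epoxide 5 (not isolated), via γ-hydroxy enone 6 (not isolated)
Conditions: DMDO, acetone, 0 °C; evaporate; Et3N (0.2 equiv), CH2Cl2, 0 °C; then BzCl, pyridine, DMAP (cat.), 0 °C
Reagents that add atoms: dimethyldioxirane, CC1(C)OO1; benzoyl chloride, O=C(Cl)c1ccccc1
Why: Electrophilic epoxidation of the isolated C2=C3 alkene takes place on the face opposite the cis-fused dioxolane (sets the C3–O bond trans to C4–O), the doubly activated C1–H then allows amine-catalysed E1cB opening of the β,γ-epoxy ketone to the γ-hydroxy enone (C1=C2 formed, C3 retained), and the new secondary alcohol is acylated in the same flask (epoxidation / epoxide-to-allylic-alcohol isomerisation / O-benzoylation).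

**Step 4**
Reactants: 7 [(3aS,7R,7aS)-7-(benzoyloxy)-2,2-dimethyl-4-oxo-3a,4,7,7a-tetrahydro-1,3-benzodioxol-5-yl]methyl benzoate
Product: 8 [(3R,4R,5S)-3-(benzoyloxy)-4,5-dihydroxy-6-oxocyclohex-1-en-1-yl]methyl benzoate
Conditions: TFA–H2O (9:1), 0 °C
Reagents that add atoms: none
Why: Acid-catalysed hydrolysis of the isopropylidene acetal; the benzoates and the enone tolerate brief cold aqueous TFA, acidic medium suppresses benzoyl migration, and no stereocentre is touched (acetal deprotection).

**Step 5**
Reactants: 8 [(3R,4R,5S)-3-(benzoyloxy)-4,5-dihydroxy-6-oxocyclohex-1-en-1-yl]methyl benzoate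
Product: 9 [(3R,4R,5R,6S)-3-(benzoyloxy)-4,5,6-trihydroxycyclohex-1-en-1-yl]methyl benzoate
Conditions: Me4NBH(OAc)3, MeCN–AcOH (1:1), −30 °C
Reagents that add atoms: none
Why: Evans–Saksena hydroxyl-directed reduction: the C4 and C5 hydroxyls, both on the same face, bind boron and deliver hydride intramolecularly to that face of the C6 carbonyl, giving the C6 alcohol trans to C5–OH and 1,3-anti to C4–OH (6S), while the mild acidic reagent leaves the benzoates and the alkene alone.

**Compound list**
1 | (3aS,6aS)-2,2-dimethyl-3a,6a-dihydro-4H-cyclopenta[d][1,3]dioxol-4-one | O=C1C=C[C@@H]2OC(C)(C)O[C@@H]21 | starting material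
2 | vinylmagnesium bromide | C=C[Mg]Br | starting material
3 | (3aS,4R,6aS)-4-ethenyl-2,2-dimethyl-3a,6a-dihydro-4H-cyclopenta[d][1,3]dioxol-4-ol (vinyl trans to the dioxolane) | C=C[C@@]1(O)C=C[C@@H]2OC(C)(C)O[C@@H]21 | intermediate
4 | [(3aS,7aS)-2,2-dimethyl-4-oxo-3a,4,5,7a-tetrahydro-1,3-benzodioxol-5-yl]methyl benzoate (epimers at C-5 of this name) | O=C(OCC1C=C[C@@H]2OC(C)(C)O[C@@H]2C1=O)c1ccccc1 | intermediate
5 | [(3aS,7aS)-6,7-epoxy-2,2-dimethyl-4-oxohexahydro-1,3-benzodioxol-5-yl]methyl benzoate, oxirane trans to the dioxolane (epimers at C-5) | O=C(OCC1[C@H]2O[C@H]2[C@@H]3OC(C)(C)O[C@@H]3C1=O)c1ccccc1 | intermediate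
6 | [(3aS,7R,7aS)-7-hydroxy-2,2-dimethyl-4-oxo-3a,4,7,7a-tetrahydro-1,3-benzodioxol-5-yl]methyl benzoate | O=C(OCC1=C[C@@H](O)[C@@H]2OC(C)(C)O[C@@H]2C1=O)c1ccccc1 | intermediate
7 | [(3aS,7R,7aS)-7-(benzoyloxy)-2,2-dimethyl-4-oxo-3a,4,7,7a-tetrahydro-1,3-benzodioxol-5-yl]methyl benzoate | O=C(OCC1=C[C@@H](OC(=O)c2ccccc2)[C@@H]3OC(C)(C)O[C@@H]3C1=O)c1ccccc1 | intermediate
8 | [(3R,4R,5S)-3-(benzoyloxy)-4,5-dihydroxy-6-oxocyclohex-1-en-1-yl]methyl benzoate | O=C(OCC1=C[C@@H](OC(=O)c2ccccc2)[C@H](O)[C@H](O)C1=O)c1ccccc1 | intermediate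
9 | [(3R,4R,5R,6S)-3-(benzoyloxy)-4,5,6-trihydroxycyclohex-1-en-1-yl]methyl benzoate (CNP0178138.1) | O=C(OCC1=C[C@@H](OC(=O)c2ccccc2)[C@H](O)[C@H](O)[C@H]1O)c1ccccc1 | target

**Totals**
Total steps: 5. Longest linear sequence: 5.

**Three steps most likely to fail**

Step 2 (the proposed new ring expansion). Risks are benzoyloxy-radical attack on the ring alkene or on allylic C–H, and trapping of the C1 radical before it rearranges. The fallback uses the known β-oxido-carbenoid ring enlargement; it sets out from 1 and returns at 4. Dibromomethyllithium (CH2Br2, LDA, THF, −78 °C) adds to the ketone of 1 to give the dibromomethyl carbinol F1. Treatment with n-BuLi (2.2 equiv, −95 °C) forms the β-oxido carbenoid, whose 1,2-alkenyl shift gives the lithium dienolate of the six-membered ketone. Quenching that enolate with monomeric formaldehyde gives the hydroxymethyl ketone F2, and BzCl/pyridine at 0 °C converts it into 4.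

Step 3 (epoxidation, isomerisation, benzoylation). Risks are base-induced loss of benzoate from the β-benzoyloxy ketone, conjugation of the alkene before it is oxidised, and imperfect facial selectivity. The fallback avoids both epoxide and base; it sets out from 4 and returns at 6. A Schenck ene reaction (O2, tetraphenylporphyrin, hν, CH2Cl2, −20 °C) removes the C1–H and places oxygen on C3 on the face away from the dioxolane, giving the allylic hydroperoxide F3. Reduction with PPh3 gives 6, which is benzoylated as in the route.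

Step 5 (directed reduction). Risk is incomplete facial control, or no reaction if neither hydroxyl can reach the carbonyl. The fallback inverts a wrongly configured alcohol instead; it sets out from 7 and returns at 9. Luche reduction (NaBH4, CeCl3, MeOH, −78 °C) of 7 attacks from the convex face and gives the cis alcohol F4 (C6–OH on the dioxolane side). Mitsunobu reaction with chloroacetic acid (PPh3, DIAD, THF) inverts C6 to give the chloroacetate F5. Thiourea/NaHCO3 in EtOH removes the chloroacetyl group selectively to give the alcohol F6, and TFA–H2O then cleaves the acetal to give 9.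

**Further compounds**
F1 | step 2 | (3aS,4R,6aS)-4-(dibromomethyl)-2,2-dimethyl-3a,6a-dihydro-4H-cyclopenta[d][1,3]dioxol-4-ol | BrC(Br)[C@@]1(O)C=C[C@@H]2OC(C)(C)O[C@@H]21
F2 | step 2 | (3aS,7aS)-5-(hydroxymethyl)-2,2-dimethyl-5,7a-dihydro-1,3-benzodioxol-4(3aH)-one (epimers at C-5) | OCC1C=C[C@@H]2OC(C)(C)O[C@@H]2C1=O
F3 | step 3 | hydroperoxide analogue of 6 (OOH in place of the C3 OH, same configuration) | O=C(OCC1=C[C@@H](OO)[C@@H]2OC(C)(C)O[C@@H]2C1=O)c1ccccc1
F4 | step 5 | C6 alcohol from 7 with OH cis to the dioxolane (6-epi series) | O=C(OCC1=C[C@@H](OC(=O)c2ccccc2)[C@@H]3OC(C)(C)O[C@@H]3[C@@H]1O)c1ccccc1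
F5 | step 5 | C6 chloroacetate with the C6 oxygen trans to the dioxolane | O=C(OCC1=C[C@@H](OC(=O)c2ccccc2)[C@@H]3OC(C)(C)O[C@@H]3[C@H]1OC(=O)CCl)c1ccccc1
F6 | step 5 | 4,5-O-isopropylidene derivative of 9 | O=C(OCC1=C[C@@H](OC(=O)c2ccccc2)[C@@H]3OC(C)(C)O[C@@H]3[C@H]1O)c1ccccc1
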